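The data are simulated for substances that don't exist; scatter was added.

Take a small charge: G and L at 15 mM each, 30.0 mM of substrate together, and read what the south-east run says about it.

the same everywhere: G 15 mM; L 15 mM
- south-east: J 75 mM; run made earlier
- flask: J 37.5 mM; time 4.0 h

south-east run (percent of the G and L together charged)

| time / min | Z / % |
|---|---|
| 3.00 | 11 |
| 10.0 | 36 |
| 15.0 | 43 |
| 25.0 | 45 |
| 40.0 | 53 |
| 50.0 | 54 |

(scatter of a reading: 2 percentage points)

- Q is single-handed; G and L are mirror images of each other, charged as a racemate, each of them at the stated concentration
- as a solid, counted per litre of solution: J
- at the start none of J is in solution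
- Q is what J becomes in solution
- the handed part of Q does not stay in what it makes, so the products of the two hands are mirror images too

* Z at 4.0 h, in percent of the G and L together charged
* concentration of Q in solution at 25 min, in percent of saturation
* the change that raises the amount of Z at 4.0 h, in percent of the G and L together charged most ("none" if none brings more than 2 percentage points) (ochre / green / none)
* amount of Z at 4.0 h, in percent of the G and L together charged, after green

- ochre: doubling the dissolution coefficient of J, all else as stated
- green: doubling the solubility of J, all else as stated

Reckon Z at 4.0 h two ways. First, extend the late slope: from 25.0 min to 50.0 min Z climbs from 45% to 54%, and that line reaches 122%, more than the whole charge, so this way cheats. Second, take the plateau: the last two readings differ by 1 percentage point, less than the 2.8 points scatter of a difference, so read their mean, 53.5%, as the plateau.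

Now compute only the correction for the smaller charge of J. Z at the plateau is worth 16.1 mM, so the flask has 21.4 mM of J margin, the charge of J less what the plateau takes at one J per Z. The charge of J stands above what the plateau takes, so my own reckoning commits to Z at the plateau. But the margin counts Z and no other taker of J, so it says nothing of c_Q or of the best change, and I commit to no value for them.

The forecast gives 78% (62% to 90%), 75% (45% to 97%), none, and 75% (56% to 89%) after green, holding that “Interconversion limits the late stage”. Its Z stands above my plateau.

The flask gives 52.9%, with c_Q at 99.1% of saturation at 25 min. The best change is green, worth 3.9 points against 0.56 points for ochre, and it brings Z to 56.8%.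

    Q + G → Z (k = 0.166 /M/s)
    Q + L → E (k = 0.0801 /M/s)
    G ⇌ D (K = 0.0945, k = 0.0233 /s)
    L ⇌ D (K = 0.0945, k = 0.0233 /s)
    D → X (k = 0.00786 /s)
    J ⇌ Q, rate k6*(cs6 - [Q]) while solid is left; crystals form when [Q] > cs6 (solubility = 13.0 mM, k = 0.0284 /s)

In the flask at 4.00 h, E holds 7.98 mM and dissolved Q 13.0 mM, which is where the margin went. Reckon the neighbour with 22 mM of J the same way: its margin is 5.95 mM, less than the 8.22 mM of E and Q it ends with. J, the limiting reagent there, stands at 0% at 4.00 h, and that neighbour ends with Z at 45.9% and X at 31.2%.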